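**Strategy.** The route rests on cutting the bond between C2 of the 3,7-dioxabicyclo[3.3.0]octane core and C1 of the 4-hydroxy-3-methoxyphenyl ring. C2 is benzylic and also bonded to the ring oxygen O3, so it is treated as an anomeric carbon. An arylzinc reagent displaces a phenylsulfonyl group at C2 through the bicyclic oxocarbenium ion (O3=C2), and the convex face of the cis-fused bicycle sets the exo configuration at C2 in the same operation. The precursor is the monoaryl anomeric sulfone, whose C5 and C6 stereocentres come from an Evans syn aldol and whose second ring (C1–C8–O7) is closed by a Prins-type cyclisation of a MOM ether.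

Key step: step 10

**Remarks.**
- Numbering: C1 and C5 are the ring-fusion carbons, C2 and C6 carry the aryl groups, O3 and O7 are the ring oxygens, C4 and C8 the methylenes. The target is (1R,2S,5R,6S), cis-fused, both aryl groups exo.
- ArA = 3,4-dimethoxy-5-[(triisopropylsilyl)oxy]phenyl; ArB = 3-methoxy-4-[(triisopropylsilyl)oxy]phenyl.
- Assumption: compounds 1, 3, 4 and 14 are commercial. Compounds 10, 12 and 13 are expected as epimer mixtures at the acetal carbon; this is without consequence because that carbon becomes planar in the key step, so it is left undefined in their SMILES.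

**Step 1**
Reactants: 1 3-hydroxy-4,5-dimethoxybenzaldehyde
Product: 2 3,4-dimethoxy-5-[(triisopropylsilyl)oxy]benzaldehyde
Conditions: TIPSCl, imidazole, DMF, rt
Reagents that add atoms: triisopropylsilyl chloride, CC(C)[Si](Cl)(C(C)C)C(C)C
Why: Imidazole-promoted silyl ether formation should protect the phenol cleanly since the aldehyde is inert to TIPSCl; no stereocentre is involved.

**Step 2**
Reactants: 3 (S)-4-benzyloxazolidin-2-one; 4 pent-4-enoyl chloride
Product: 5 (S)-4-benzyl-3-(pent-4-enoyl)oxazolidin-2-one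
Conditions: n-BuLi, THF, −78 °C; then 4, −78 → 0 °C
Reagents that add atoms: none
Why: N-Acylation of the lithiated oxazolidinone with the acid chloride is the standard way to attach the chiral auxiliary and leaves its stereocentre untouched.

**Step 3**
Reactants: 5 (S)-4-benzyl-3-(pent-4-enoyl)oxazolidin-2-one; 2 3,4-dimethoxy-5-[(triisopropylsilyl)oxy]benzaldehyde
Product: 6 (S)-4-benzyl-3-{(S)-2-[(S)-hydroxy(ArA)methyl]pent-4-enoyl}oxazolidin-2-one
Conditions: Bu2BOTf, iPr2NEt, CH2Cl2, −78 → 0 °C; then 2, −78 → 0 °C; pH 7 buffer, MeOH, H2O2, 0 °C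
Reagents that add atoms: none
Why: Evans syn aldol reaction: the Z-boron enolate of 5 should add to the non-enolisable aldehyde through a Zimmerman–Traxler chair in which the benzyl group of the (S)-auxiliary shields one enolate face, which sets both new stereocentres (2S,3S; the future C5 and C6) with the syn relationship that later places ArA exo.

**Step 4**
Reactants: 6 (S)-4-benzyl-3-{(S)-2-[(S)-hydroxy(ArA)methyl]pent-4-enoyl}oxazolidin-2-one
Product: 7 (S)-4-benzyl-3-{(S)-2-[(S)-(methoxymethoxy)(ArA)methyl]pent-4-enoyl}oxazolidin-2-one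
Conditions: MOMCl, iPr2NEt, Bu4NI (cat.), CH2Cl2, 0 → 40 °C
Reagents that add atoms: chloromethyl methyl ether, COCCl
Why: O-Alkylation of the secondary alcohol (MOM ether formation) should proceed under non-enolising amine conditions; it differentiates O7 from the later O3 and installs the future C8 as a latent formaldehyde oxocarbenium ion.

**Step 5**
Reactants: 7 (S)-4-benzyl-3-{(S)-2-[(S)-(methoxymethoxy)(ArA)methyl]pent-4-enoyl}oxazolidin-2-one
Product: 8 (R)-2-[(S)-(methoxymethoxy)(ArA)methyl]pent-4-en-1-ol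
Conditions: LiBH4, MeOH (2 equiv), THF, 0 °C
Reagents that add atoms: none
Why: Reductive cleavage of the N-acyloxazolidinone with LiBH4 should give the primary alcohol (the future C4–O3 unit) without epimerisation and without touching the alkene, MOM or silyl ether, and returns the auxiliary.

**Step 6**
Reactants: 8 (R)-2-[(S)-(methoxymethoxy)(ArA)methyl]pent-4-en-1-ol
Product: 10 (4R)-4-[(S)-(methoxymethoxy)(ArA)methyl]oxolan-2-ol, via hydroxy aldehyde 9 (not isolated)
Conditions: OsO4 (2 mol %), NaIO4, 2,6-lutidine, dioxane/H2O 3:1, rt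
Reagents that add atoms: osmium tetroxide (catalytic, regenerated by periodate), O=[Os](=O)(=O)=O; sodium periodate, [Na+].[O-]I(=O)(=O)=O
Why: Lemieux–Johnson oxidative cleavage of the terminal alkene should give the aldehyde, which closes spontaneously with the primary alcohol to the five-membered lactol; OsO4/NaIO4 is chosen over ozone to spare the electron-rich arene.

**Step 7**
Reactants: 10 (4R)-4-[(S)-(methoxymethoxy)(ArA)methyl]oxolan-2-ol
Product: 12 (1R,5R,6S)-6-(ArA)-2-methoxy-3,7-dioxabicyclo[3.3.0]octane, via dihydrofuran enol ether 11 (not isolated)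
Conditions: TMSOTf (3 equiv), iPr2NEt (2.5 equiv), CH2Cl2, −78 → −20 °C; then Et3N
Reagents that add atoms: none
Why: Prins-type cyclisation: TMSOTf/amine should first convert the lactol into the cyclic enol ether 11 (acetal-to-enol-ether elimination) and then ionise the MOM ether to the O7=C8 oxocarbenium ion, which is attacked by the nucleophilic β-carbon (C1) of the enol ether; the tether forces the cis ring fusion and so fixes C1, and the resulting bicyclic oxocarbenium ion is captured by the methoxy group released from the MOM ether.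

**Step 8**
Reactants: 12 (1R,5R,6S)-6-(ArA)-2-methoxy-3,7-dioxabicyclo[3.3.0]octane
Product: 13 (1R,5R,6S)-6-(ArA)-2-(phenylsulfonyl)-3,7-dioxabicyclo[3.3.0]octane
Conditions: PhSO2H, CaCl2, CH2Cl2, rt
Reagents that add atoms: benzenesulfinic acid, O=S(O)c1ccccc1
Why: Acid-mediated exchange of the anomeric methoxy group for sulfinate through the oxocarbenium ion (S-alkylation of the sulfinic acid) should give the anomeric sulfone, driven by CaCl2 binding the methanol; C1, C5 and C6 are not involved.

**Step 9**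
Reactants: 14 4-bromo-2-methoxyphenol
Product: 15 (4-bromo-2-methoxyphenoxy)triisopropylsilane
Conditions: TIPSCl, imidazole, DMF, rt
Reagents that add atoms: triisopropylsilyl chloride, CC(C)[Si](Cl)(C(C)C)C(C)C
Why: Imidazole-promoted silylation should mask the phenol so that the aryl bromide can be converted into an organometallic reagent.

**Step 10**
Reactants: 15 (4-bromo-2-methoxyphenoxy)triisopropylsilane; 13 (1R,5R,6S)-6-(ArA)-2-(phenylsulfonyl)-3,7-dioxabicyclo[3.3.0]octane
Product: 18 (1R,2S,5R,6S)-6-(ArA)-2-(ArB)-3,7-dioxabicyclo[3.3.0]octane, via aryl Grignard reagent 16 (not isolated), via arylzinc bromide 17 (not isolated)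
Conditions: 15, Mg, THF, rt; ZnBr2 (1 equiv per Grignard), THF, 0 °C; then 13, THF, rt
Reagents that add atoms: none
Why: Zn(II) and Mg(II) should coordinate the sulfinate oxygens and ionise the C2–S bond of 13 to the bicyclic oxocarbenium ion (O3=C2), to which the arylzinc bromide transfers its aryl group at the carbon that carried bromine in 15. The closest known reaction type is the substitution of 2-(phenylsulfonyl) cyclic ethers by arylzinc reagents, a C-glycosylation-type SN1 process. No ring is closed. The new stereocentre C2 is under substrate control: the cis-fused 3,7-dioxabicyclo[3.3.0]octane is V-shaped and the aryl group enters on its convex face, anti to the C1–C8 bond, which gives the exo (2S) configuration. The step needs exo over endo selectivity, secured by the ring fusion at C1, and a single arene position, secured by the C–Zn bond para to the silyloxy group; both C2 epimers of 13 converge on the same cation. C6 is not at risk because its benzylic C–O bond carries no leaving group that these mild Lewis acids can ionise.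

**Step 11**
Reactants: 18 (1R,2S,5R,6S)-6-(ArA)-2-(ArB)-3,7-dioxabicyclo[3.3.0]octane
Product: 19 (1R,2S,5R,6S)-6-(3-hydroxy-4,5-dimethoxyphenyl)-2-(4-hydroxy-3-methoxyphenyl)-3,7-dioxabicyclo[3.3.0]octane
Conditions: TBAF, AcOH, THF, 0 °C
Reagents that add atoms: none
Why: Fluoride-mediated cleavage of both aryl silyl ethers, buffered with acetic acid so that the p-hydroxybenzylic ether at C2 sees neither free phenoxide nor strong acid, should release the target without epimerisation.

**Compound list**
1 | 3-hydroxy-4,5-dimethoxybenzaldehyde | O=Cc1cc(O)c(OC)c(OC)c1 | starting material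
2 | 3,4-dimethoxy-5-[(triisopropylsilyl)oxy]benzaldehyde | O=Cc1cc(O[Si](C(C)C)(C(C)C)C(C)C)c(OC)c(OC)c1 | intermediate
3 | (S)-4-benzyloxazolidin-2-one | O=C1N[C@@H](Cc2ccccc2)CO1 | starting material
4 | pent-4-enoyl chloride | C=CCCC(Cl)=O | starting material
5 | (S)-4-benzyl-3-(pent-4-enoyl)oxazolidin-2-one | O=C1OC[C@H](Cc2ccccc2)N1C(=O)CCC=C | intermediate
6 | (S)-4-benzyl-3-{(S)-2-[(S)-hydroxy(ArA)methyl]pent-4-enoyl}oxazolidin-2-one | O=C1OC[C@H](Cc2ccccc2)N1C(=O)[C@@H](CC=C)[C@H](O)c1cc(O[Si](C(C)C)(C(C)C)C(C)C)c(OC)c(OC)c1 | intermediate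
7 | (S)-4-benzyl-3-{(S)-2-[(S)-(methoxymethoxy)(ArA)methyl]pent-4-enoyl}oxazolidin-2-one | O=C1OC[C@H](Cc2ccccc2)N1C(=O)[C@@H](CC=C)[C@H](OCOC)c1cc(O[Si](C(C)C)(C(C)C)C(C)C)c(OC)c(OC)c1 | intermediate
8 | (R)-2-[(S)-(methoxymethoxy)(ArA)methyl]pent-4-en-1-ol | OC[C@@H](CC=C)[C@H](OCOC)c1cc(O[Si](C(C)C)(C(C)C)C(C)C)c(OC)c(OC)c1 | intermediate
9 | (3R,4S)-3-(hydroxymethyl)-4-(methoxymethoxy)-4-(ArA)butanal | O=CC[C@H](CO)[C@H](OCOC)c1cc(O[Si](C(C)C)(C(C)C)C(C)C)c(OC)c(OC)c1 | intermediate
10 | (4R)-4-[(S)-(methoxymethoxy)(ArA)methyl]oxolan-2-ol (anomers) | OC1C[C@H](CO1)[C@H](OCOC)c1cc(O[Si](C(C)C)(C(C)C)C(C)C)c(OC)c(OC)c1 | intermediate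
11 | (R)-3-[(S)-(methoxymethoxy)(ArA)methyl]-2,3-dihydrofuran | C1=C[C@H](CO1)[C@H](OCOC)c1cc(O[Si](C(C)C)(C(C)C)C(C)C)c(OC)c(OC)c1 | intermediate
12 | (1R,5R,6S)-6-(ArA)-2-methoxy-3,7-dioxabicyclo[3.3.0]octane (C2 epimers) | COC1OC[C@H]2[C@@H]1CO[C@@H]2c1cc(O[Si](C(C)C)(C(C)C)C(C)C)c(OC)c(OC)c1 | intermediate
13 | (1R,5R,6S)-6-(ArA)-2-(phenylsulfonyl)-3,7-dioxabicyclo[3.3.0]octane (C2 epimers) | O=S(=O)(c1ccccc1)C1OC[C@H]2[C@@H]1CO[C@@H]2c1cc(O[Si](C(C)C)(C(C)C)C(C)C)c(OC)c(OC)c1 | intermediate
14 | 4-bromo-2-methoxyphenol | COc1cc(Br)ccc1O | starting material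
15 | (4-bromo-2-methoxyphenoxy)triisopropylsilane | COc1cc(Br)ccc1O[Si](C(C)C)(C(C)C)C(C)C | intermediate
16 | {3-methoxy-4-[(triisopropylsilyl)oxy]phenyl}magnesium bromide | COc1cc([Mg]Br)ccc1O[Si](C(C)C)(C(C)C)C(C)C | intermediate
17 | {3-methoxy-4-[(triisopropylsilyl)oxy]phenyl}zinc bromide | COc1cc([Zn]Br)ccc1O[Si](C(C)C)(C(C)C)C(C)C | intermediate
18 | (1R,2S,5R,6S)-6-(ArA)-2-(ArB)-3,7-dioxabicyclo[3.3.0]octane | COc1cc([C@H]2OC[C@H]3[C@@H]2CO[C@@H]3c2cc(O[Si](C(C)C)(C(C)C)C(C)C)c(OC)c(OC)c2)ccc1O[Si](C(C)C)(C(C)C)C(C)C | intermediate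
19 | (1R,2S,5R,6S)-6-(3-hydroxy-4,5-dimethoxyphenyl)-2-(4-hydroxy-3-methoxyphenyl)-3,7-dioxabicyclo[3.3.0]octane | COc1cc([C@H]2OC[C@H]3[C@@H]2CO[C@@H]3c2cc(O)c(OC)c(OC)c2)ccc1O | target

**Step count.** Total: 11 steps. Longest linear sequence: 9 steps (steps 1, 3, 4, 5, 6, 7, 8, 10, 11).

**Steps most likely to fail**

Step 7. The attack of the enol ether on the O7=C8 oxocarbenium ion follows a 5-endo trajectory at that unit and may be slower than intermolecular oligomerisation of the enol ether or loss of the MOM group. The C1–C8 bond would then be made by enolate alkylation instead. Setting out from lactol 10, oxidation (TEMPO, PhI(OAc)2) should give the lactone (4R)-4-[(S)-(methoxymethoxy)(ArA)methyl]oxolan-2-one F1. Me2BBr at −78 °C should convert its MOM ether into the bromomethyl ether (4R)-4-[(S)-(bromomethoxy)(ArA)methyl]oxolan-2-one F2. LiHMDS should then close the ring by 5-exo-tet C-alkylation of the lactone enolate, which can only give the cis-fused lactone (1R,5R,6S)-6-(ArA)-3,7-dioxabicyclo[3.3.0]octan-2-one F3. DIBAL-H reduction with in situ acetylation should give the anomeric acetate (1R,5R,6S)-6-(ArA)-3,7-dioxabicyclo[3.3.0]octan-2-yl acetate F4, which with PhSO2H/CaCl2 comes back to the route at sulfone 13.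

Step 10. The substitution may be diverted by elimination of benzenesulfinic acid to the bicyclic enol ether, or the aryl transfer may show incomplete facial selectivity. The C2–aryl bond would then be made by carbonyl addition and the O3–C2 bond closed afterwards. Setting out from acetal 12, mild aqueous acid should give the lactol (1R,5R,6S)-6-(ArA)-3,7-dioxabicyclo[3.3.0]octan-2-ol F5. An excess of Grignard reagent 16 should add to its open hydroxy aldehyde form to give the diol {(2S,3R,4R)-2-(ArA)-4-[hydroxy(ArB)methyl]oxolan-3-yl}methanol F6 as carbinol epimers. Acid-catalysed cyclodehydration through the p-silyloxybenzylic cation, which is stereoconvergent and should favour exo closure, comes back to the route at 18.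

Step 8. The sulfinic acid may ionise the benzylic C6–O7 bond and erode the C6 configuration, or the exchange equilibrium may not move to the sulfone. The sulfone would then be bypassed. Setting out from acetal 12, BF3·OEt2 and the diarylcuprate prepared from 16 and CuBr·SMe2 (Lewis-acid-mediated substitution of an acetal by an organocopper reagent) should give 18 directly, where the fallback comes back to the route; no new compound is made.

**Further compounds**
F1 | step 7 | (4R)-4-[(S)-(methoxymethoxy)(ArA)methyl]oxolan-2-one | O=C1C[C@H](CO1)[C@H](OCOC)c1cc(O[Si](C(C)C)(C(C)C)C(C)C)c(OC)c(OC)c1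
F2 | step 7 | (4R)-4-[(S)-(bromomethoxy)(ArA)methyl]oxolan-2-one | O=C1C[C@H](CO1)[C@H](OCBr)c1cc(O[Si](C(C)C)(C(C)C)C(C)C)c(OC)c(OC)c1
F3 | step 7 | (1R,5R,6S)-6-(ArA)-3,7-dioxabicyclo[3.3.0]octan-2-one | O=C1OC[C@H]2[C@@H]1CO[C@@H]2c1cc(O[Si](C(C)C)(C(C)C)C(C)C)c(OC)c(OC)c1
F4 | step 7 | (1R,5R,6S)-6-(ArA)-3,7-dioxabicyclo[3.3.0]octan-2-yl acetate (C2 epimers) | CC(=O)OC1OC[C@H]2[C@@H]1CO[C@@H]2c1cc(O[Si](C(C)C)(C(C)C)C(C)C)c(OC)c(OC)c1
F5 | step 10 | (1R,5R,6S)-6-(ArA)-3,7-dioxabicyclo[3.3.0]octan-2-ol (anomers) | OC1OC[C@H]2[C@@H]1CO[C@@H]2c1cc(O[Si](C(C)C)(C(C)C)C(C)C)c(OC)c(OC)c1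
F6 | step 10 | {(2S,3R,4R)-2-(ArA)-4-[hydroxy(ArB)methyl]oxolan-3-yl}methanol (carbinol epimers) | OC[C@H]1[C@@H](C(O)c2ccc(O[Si](C(C)C)(C(C)C)C(C)C)c(OC)c2)CO[C@@H]1c1cc(O[Si](C(C)C)(C(C)C)C(C)C)c(OC)c(OC)c1
F0 | step 8 | none | none
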